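## Retrosynthetic overview

1. Target ⇒ one fully acyclic C25 precursor with an α‑propanoyloxy methyl ester at one end and an N‑(phosphonoacetyl)‑α‑amino ketone at the other. Both heterocycles are closed last, in one flask with one base: the γ‑lactam first (intramolecular HWE), the tetronic acid second (Dieckmann).
2. Acyclic precursor ⇒ diene C–C bond by oxidative Heck vinylation of a "West" terminal alkene with an "East" (E)‑2‑methylalkenyl boronate.
3. West ⇒ (S)‑β‑citronellene (chain methine stereocentre) → aldehyde → (Z)‑alkenyl iodide → opening of methyl (S)‑glycidate (carbinol stereocentre) with O‑propanoylation in the same flask.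
4. East ⇒ methyl hex‑5‑ynoate → Cu‑catalysed methylboration → acid → bromomethyl ketone → isopentylamine, then phosphonoacetylation.

Assumption: the SMILES is taken as written, i.e. (5S) at the tetronic acid carbon, (S) at the chain methine, 2′Z and 7′E,9′E alkenes; Bpin = 4,4,5,5‑tetramethyl‑1,3,2‑dioxaborolan‑2‑yl.

## Route

Step 1
Reactants: 1 (3S)‑3,7‑dimethylocta‑1,6‑diene [(S)‑β‑citronellene]
Product: 2 (4S)‑4‑methylhex‑5‑enal
Conditions: O3, CH2Cl2, −78 °C (Sudan Red 7B end‑point); Me2S, −78 °C → rt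
Reagents that add atoms: ozone, [O-][O+]=O
Why: Chemoselective ozonolysis works because the electron‑rich trisubstituted alkene reacts with ozone much faster than the monosubstituted vinyl group, so titration to the dye end‑point cleaves only the isopropylidene and leaves the (S)‑methine and the vinyl group untouched.

Step 2
Reactants: 2 (4S)‑4‑methylhex‑5‑enal
Product: 3 (3S,6Z)‑7‑iodo‑3‑methylocta‑1,6‑diene
Conditions: EtPPh3I, n‑BuLi, THF, rt; I2, −78 °C; NaHMDS, −20 °C; 2, −78 °C → rt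
Reagents that add atoms: ethyltriphenylphosphonium iodide, CC[P+](c1ccccc1)(c1ccccc1)c1ccccc1.[I-]; iodine, II
Why: The Stork–Zhao Wittig olefination of an aliphatic aldehyde with the α‑iodoethylidene ylide gives the (Z)‑2‑iodo‑2‑alkene (iodine cis to the chain) under kinetic control, which fixes the geometry of the later trisubstituted alkene.

Step 3
Reactants: 3 (3S,6Z)‑7‑iodo‑3‑methylocta‑1,6‑diene; 4 methyl (2S)‑oxirane‑2‑carboxylate [methyl (S)‑glycidate]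
Product: 8 methyl (2S,4Z,8S)‑4,8‑dimethyl‑2‑(propanoyloxy)deca‑4,9‑dienoate, via [(2E,6S)‑6‑methylocta‑2,7‑dien‑2‑yl]lithium 5 (not isolated), via bromo[(2Z,6S)‑6‑methylocta‑2,7‑dien‑2‑yl]magnesium 6 (not isolated), via bromomagnesium (2S,4Z,8S)‑1‑methoxy‑4,8‑dimethyl‑1‑oxodeca‑4,9‑dien‑2‑olate 7 (not isolated)
Conditions: t‑BuLi (2.05 equiv), Et2O, −78 °C; MgBr2·OEt2, −78 → −40 °C; CuI (10 mol %), 4, THF, −40 °C; (EtCO)2O, DMAP (cat.), −40 °C → rt
Reagents that add atoms: propanoic anhydride, CCC(=O)OC(=O)CC; (atoms only in intermediates 5–7: tert‑butyllithium, [Li]C(C)(C)C; magnesium bromide, Br[Mg]Br)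
Why: Iodine–lithium exchange and transmetalation retain the alkene geometry, and the copper‑catalysed SN2 epoxide opening occurs at the unsubstituted C3 of the glycidate, so the (S)‑C2–O stereocentre comes unchanged from the chiral pool before the magnesium alkoxide is O‑acylated in the same flask.

Step 4
Reactants: 9 methyl hex‑5‑ynoate
Product: 10 methyl (5E)‑5‑methyl‑6‑(Bpin)hex‑5‑enoate
Conditions: B2pin2, MeI, CuCl (5 mol %), Xantphos (5 mol %), LiOt‑Bu, THF, rt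
Reagents that add atoms: bis(pinacolato)diboron, CC1(C)OB(OC1(C)C)B1OC(C)(C)C(C)(C)O1; iodomethane, CI
Why: In this copper‑catalysed carboboration, syn borylcupration of the terminal alkyne puts boron on the terminal carbon and methylation of the alkenylcopper with MeI proceeds with retention, giving the (E)‑2‑methylalkenyl boronate.

Step 5
Reactants: 10 methyl (5E)‑5‑methyl‑6‑(Bpin)hex‑5‑enoate
Product: 11 (5E)‑5‑methyl‑6‑(Bpin)hex‑5‑enoic acid
Conditions: LiOH, THF/H2O, 0 °C → rt; 1 M HCl to pH 3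
Reagents that add atoms: lithium hydroxide, [Li+].[OH-]
Why: This is a standard saponification (BAc2 ester hydrolysis) under mild conditions that a pinacol alkenylboronate tolerates.

Step 6
Reactants: 11 (5E)‑5‑methyl‑6‑(Bpin)hex‑5‑enoic acid
Product: 14 (6E)‑1‑bromo‑6‑methyl‑7‑(Bpin)hept‑6‑en‑2‑one, via (5E)‑5‑methyl‑6‑(Bpin)hex‑5‑enoyl chloride 12 (not isolated), via (6E)‑1‑diazo‑6‑methyl‑7‑(Bpin)hept‑6‑en‑2‑one 13 (not isolated)
Conditions: (COCl)2, DMF (cat.), CH2Cl2, 0 °C → rt; TMSCHN2, THF/MeCN, 0 °C; HBr (33 % in AcOH), −20 → 0 °C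
Reagents that add atoms: (trimethylsilyl)diazomethane, C[Si](C)(C)C=[N+]=[N-]; hydrogen bromide, Br; (Cl only in intermediate 12: oxalyl chloride, ClC(=O)C(=O)Cl)
Why: Acid chloride formation, Arndt–Eistert‑type acylation of the diazoalkane and hydrobromination of the diazoketone (loss of N2) give the one‑carbon‑homologated bromomethyl ketone without any organometallic that would attack boron.

Step 7
Reactants: 14 (6E)‑1‑bromo‑6‑methyl‑7‑(Bpin)hept‑6‑en‑2‑one; 15 3‑methylbutan‑1‑amine (isopentylamine); 16 2‑(diethoxyphosphoryl)acetic acid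
Product: 18 diethyl [2‑{(3‑methylbutyl)[(6E)‑6‑methyl‑2‑oxo‑7‑(Bpin)hept‑6‑en‑1‑yl]amino}‑2‑oxoethyl]phosphonate, via (6E)‑6‑methyl‑1‑[(3‑methylbutyl)amino]‑7‑(Bpin)hept‑6‑en‑2‑one 17 (not isolated)
Conditions: 15 (3 equiv), THF, −20 °C; filter, concentrate; 16, DCC, HOBt (cat.), CH2Cl2, 0 °C → rt
Reagents that add atoms: none
Why: SN2 amination of the α‑bromoketone with excess primary amine is followed at once by carbodiimide amide coupling of the secondary amine, before the α‑amino ketone can self‑condense.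

Step 8
Reactants: 8 methyl (2S,4Z,8S)‑4,8‑dimethyl‑2‑(propanoyloxy)deca‑4,9‑dienoate; 18 diethyl [2‑{(3‑methylbutyl)[(6E)‑6‑methyl‑2‑oxo‑7‑(Bpin)hept‑6‑en‑1‑yl]amino}‑2‑oxoethyl]phosphonate
Product: 19 methyl (2S,4Z,8S,9E,11E)‑17‑{[2‑(diethoxyphosphoryl)acetyl](3‑methylbutyl)amino}‑4,8,12‑trimethyl‑16‑oxo‑2‑(propanoyloxy)heptadeca‑4,9,11‑trienoate
Conditions: 18 (1.5 equiv), Pd(OAc)2/1,2‑bis(phenylsulfinyl)ethane (10 mol %), 2,6‑dimethylbenzoquinone, AcOH, THF, rt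
Reagents that add atoms: none
Why: In this oxidative Heck vinylation (Pd(II)/bis‑sulfoxide with quinone reoxidant) the alkenylboronate transmetalates with retention, inserts into the terminal alkene and β‑hydride elimination toward the conjugated position gives the (E,E)‑diene without Pd–H isomerisation, so the allylic stereocentre and the Z‑alkene are not touched.

Step 9
Reactants: 19 methyl (2S,4Z,8S,9E,11E)‑17‑{[2‑(diethoxyphosphoryl)acetyl](3‑methylbutyl)amino}‑4,8,12‑trimethyl‑16‑oxo‑2‑(propanoyloxy)heptadeca‑4,9,11‑trienoate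
Product: 21 (5S)‑4‑hydroxy‑3‑methyl‑5‑{(2Z,6S,7E,9E)‑2,6,10‑trimethyl‑13‑[1‑(3‑methylbutyl)‑5‑oxo‑2,5‑dihydro‑1H‑pyrrol‑3‑yl]trideca‑2,7,9‑trien‑1‑yl}furan‑2(5H)‑one, via methyl (2S,4Z,8S,9E,11E)‑4,8,12‑trimethyl‑15‑[1‑(3‑methylbutyl)‑5‑oxo‑2,5‑dihydro‑1H‑pyrrol‑3‑yl]‑2‑(propanoyloxy)pentadeca‑4,9,11‑trienoate 20 (not isolated)
Conditions: LiHMDS (1.1 equiv), THF, −78 → 0 °C; LiHMDS (2.5 equiv), −78 °C → rt; 1 M HCl
Reagents that add atoms: none
Why: One base triggers both ring closures in one flask, the phosphonate carbanion closing onto the neighbouring ketone (intramolecular Horner–Wadsworth–Emmons reaction, giving the α,β‑unsaturated γ‑lactam) and the propanoate enolate closing onto the methyl ester (Dieckmann cyclisation, driven by formation of the lithium tetronate), while the C5 stereocentre is carried over from 19 because kinetic deprotonation occurs at the unhindered propanoyl CH2.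

## Compound list

1 | (3S)‑3,7‑dimethylocta‑1,6‑diene, (S)‑β‑citronellene | CC(C)=CCC[C@H](C)C=C | starting material
2 | (4S)‑4‑methylhex‑5‑enal | O=CCC[C@H](C)C=C | intermediate
3 | (3S,6Z)‑7‑iodo‑3‑methylocta‑1,6‑diene | C/C(I)=C/CC[C@H](C)C=C | intermediate
4 | methyl (2S)‑oxirane‑2‑carboxylate, methyl (S)‑glycidate | COC(=O)[C@@H]1CO1 | starting material
5 | [(2E,6S)‑6‑methylocta‑2,7‑dien‑2‑yl]lithium (Li cis to the chain) | C/C([Li])=C/CC[C@H](C)C=C | intermediate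
6 | bromo[(2Z,6S)‑6‑methylocta‑2,7‑dien‑2‑yl]magnesium | C/C([Mg]Br)=C/CC[C@H](C)C=C | intermediate
7 | bromomagnesium (2S,4Z,8S)‑1‑methoxy‑4,8‑dimethyl‑1‑oxodeca‑4,9‑dien‑2‑olate | COC(=O)[C@H](C/C(C)=C\CC[C@H](C)C=C)O[Mg]Br | intermediate
8 | methyl (2S,4Z,8S)‑4,8‑dimethyl‑2‑(propanoyloxy)deca‑4,9‑dienoate | COC(=O)[C@H](C/C(C)=C\CC[C@H](C)C=C)OC(=O)CC | intermediate
9 | methyl hex‑5‑ynoate | COC(=O)CCCC#C | starting material
10 | methyl (5E)‑5‑methyl‑6‑(4,4,5,5‑tetramethyl‑1,3,2‑dioxaborolan‑2‑yl)hex‑5‑enoate | COC(=O)CCC/C(C)=C/B1OC(C)(C)C(C)(C)O1 | intermediate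
11 | (5E)‑5‑methyl‑6‑(4,4,5,5‑tetramethyl‑1,3,2‑dioxaborolan‑2‑yl)hex‑5‑enoic acid | OC(=O)CCC/C(C)=C/B1OC(C)(C)C(C)(C)O1 | intermediate
12 | (5E)‑5‑methyl‑6‑(4,4,5,5‑tetramethyl‑1,3,2‑dioxaborolan‑2‑yl)hex‑5‑enoyl chloride | ClC(=O)CCC/C(C)=C/B1OC(C)(C)C(C)(C)O1 | intermediate
13 | (6E)‑1‑diazo‑6‑methyl‑7‑(4,4,5,5‑tetramethyl‑1,3,2‑dioxaborolan‑2‑yl)hept‑6‑en‑2‑one | [N-]=[N+]=CC(=O)CCC/C(C)=C/B1OC(C)(C)C(C)(C)O1 | intermediate
14 | (6E)‑1‑bromo‑6‑methyl‑7‑(4,4,5,5‑tetramethyl‑1,3,2‑dioxaborolan‑2‑yl)hept‑6‑en‑2‑one | BrCC(=O)CCC/C(C)=C/B1OC(C)(C)C(C)(C)O1 | intermediate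
15 | 3‑methylbutan‑1‑amine (isopentylamine) | CC(C)CCN | starting material
16 | 2‑(diethoxyphosphoryl)acetic acid | CCOP(=O)(CC(=O)O)OCC | starting material
17 | (6E)‑6‑methyl‑1‑[(3‑methylbutyl)amino]‑7‑(4,4,5,5‑tetramethyl‑1,3,2‑dioxaborolan‑2‑yl)hept‑6‑en‑2‑one | CC(C)CCNCC(=O)CCC/C(C)=C/B1OC(C)(C)C(C)(C)O1 | intermediate
18 | diethyl [2‑{(3‑methylbutyl)[(6E)‑6‑methyl‑2‑oxo‑7‑(4,4,5,5‑tetramethyl‑1,3,2‑dioxaborolan‑2‑yl)hept‑6‑en‑1‑yl]amino}‑2‑oxoethyl]phosphonate | CCOP(=O)(CC(=O)N(CCC(C)C)CC(=O)CCC/C(C)=C/B1OC(C)(C)C(C)(C)O1)OCC | intermediate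
19 | methyl (2S,4Z,8S,9E,11E)‑17‑{[2‑(diethoxyphosphoryl)acetyl](3‑methylbutyl)amino}‑4,8,12‑trimethyl‑16‑oxo‑2‑(propanoyloxy)heptadeca‑4,9,11‑trienoate | COC(=O)[C@H](C/C(C)=C\CC[C@H](C)/C=C/C=C(\C)CCCC(=O)CN(CCC(C)C)C(=O)CP(=O)(OCC)OCC)OC(=O)CC | intermediate
20 | methyl (2S,4Z,8S,9E,11E)‑4,8,12‑trimethyl‑15‑[1‑(3‑methylbutyl)‑5‑oxo‑2,5‑dihydro‑1H‑pyrrol‑3‑yl]‑2‑(propanoyloxy)pentadeca‑4,9,11‑trienoate | COC(=O)[C@H](C/C(C)=C\CC[C@H](C)/C=C/C=C(\C)CCCC1=CC(=O)N(CCC(C)C)C1)OC(=O)CC | intermediate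
21 | (5S)‑4‑hydroxy‑3‑methyl‑5‑{(2Z,6S,7E,9E)‑2,6,10‑trimethyl‑13‑[1‑(3‑methylbutyl)‑5‑oxo‑2,5‑dihydro‑1H‑pyrrol‑3‑yl]trideca‑2,7,9‑trien‑1‑yl}furan‑2(5H)‑one | CC1=C(O)[C@H](C/C(C)=C\CC[C@H](C)/C=C/C=C(\C)CCCC2=CC(=O)N(CCC(C)C)C2)OC1=O | target

## Step count and risks

Total: 9 steps. Longest linear sequence: 6 steps (9 → 10 → 11 → 14 → 18 → 19 → 21, steps 4–9); the West branch (1 → 2 → 3 → 8) joins at step 8.

**Step 9 (highest risk).** The cascade asks one base to sort four acidic sites. Possible failures are ketone enolisation stalling the HWE, Chan‑type acyl migration or epimerisation at the α‑acyloxy ester, and deconjugation of the lactam by excess base.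
Fallback, setting out from 14 (with 8) and coming back at 20: the lactam is closed under neutral conditions by an intramolecular Wittig reaction, so the base only has to do the Dieckmann closure. The Heck reaction of step 8 is run with bromoketone 14 in place of 18 to give methyl (2S,4Z,8S,9E,11E)‑17‑bromo‑4,8,12‑trimethyl‑16‑oxo‑2‑(propanoyloxy)heptadeca‑4,9,11‑trienoate F1. In one flask, 15 (1.2 equiv) with i‑Pr2NEt in THF at 0 °C gives methyl (2S,4Z,8S,9E,11E)‑4,8,12‑trimethyl‑17‑[(3‑methylbutyl)amino]‑16‑oxo‑2‑(propanoyloxy)heptadeca‑4,9,11‑trienoate F2. Ketenylidenetriphenylphosphorane (Ph3P=C=C=O, THF, 50 °C) N‑acylates it to methyl (2S,4Z,8S,9E,11E)‑4,8,12‑trimethyl‑17‑{(3‑methylbutyl)[(triphenyl‑λ5‑phosphanylidene)acetyl]amino}‑16‑oxo‑2‑(propanoyloxy)heptadeca‑4,9,11‑trienoate F3, which cyclises onto the ketone to give 20. LiHMDS (2.5 equiv, −78 °C → rt) is then added to the same flask to reach 21, so both rings still close in one operation.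

**Step 8.** The terminal alkene is α‑branched, so β‑hydride elimination toward the methine or Pd–H migration is conceivable, and the boronate partner carries a ketone and an active methylene.
Fallback, setting out from 8 and 18 and coming back at 19: the union becomes a Suzuki–Miyaura coupling of two pre‑activated partners. The alkene of 8 is borylated by a boryl‑Heck reaction (Pd2(dba)3/JessePhos, catBCl, Et3N, PhCF3, 70 °C) to methyl (2S,4Z,8S,9E)‑10‑(1,3,2‑benzodioxaborol‑2‑yl)‑4,8‑dimethyl‑2‑(propanoyloxy)deca‑4,9‑dienoate F4, which is transesterified in the same flask with pinacol to methyl (2S,4Z,8S,9E)‑4,8‑dimethyl‑2‑(propanoyloxy)‑10‑(4,4,5,5‑tetramethyl‑1,3,2‑dioxaborolan‑2‑yl)deca‑4,9‑dienoate F5. Boronate 18 is converted with retention by ipso‑iododeboronation (NIS, MeCN, 0 °C, dark) into diethyl [2‑{[(6E)‑7‑iodo‑6‑methyl‑2‑oxohept‑6‑en‑1‑yl](3‑methylbutyl)amino}‑2‑oxoethyl]phosphonate F6. F5 and F6 are joined without added base (Pd(PPh3)4, Ag2O, THF, rt) to give 19.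

**Step 3.** The hindered alkenyl Grignard may add to the glycidate ester instead of opening the epoxide, and the in‑flask acylation of the magnesium alkoxide may be incomplete.
Fallback, setting out from 3 (with 4) and coming back at 8: a nickel‑catalysed reductive cross‑electrophile coupling replaces the organometallic nucleophile (NiCl2·dme/4,4′‑di‑tert‑butyl‑2,2′‑bipyridine, NaI, Et3N·HCl, Mn, DMPU, rt). Iodide opens 4 at C3 to the iodohydrin, whose primary radical is captured by the alkenylnickel species with the C2 stereocentre untouched, giving methyl (2S,4Z,8S)‑2‑hydroxy‑4,8‑dimethyldeca‑4,9‑dienoate F7. This is propanoylated in a separate step ((EtCO)2O, Et3N, DMAP, CH2Cl2) to 8.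

## Further compounds

F1 | step 9 | methyl (2S,4Z,8S,9E,11E)‑17‑bromo‑4,8,12‑trimethyl‑16‑oxo‑2‑(propanoyloxy)heptadeca‑4,9,11‑trienoate | COC(=O)[C@H](C/C(C)=C\CC[C@H](C)/C=C/C=C(\C)CCCC(=O)CBr)OC(=O)CC
F2 | step 9 | methyl (2S,4Z,8S,9E,11E)‑4,8,12‑trimethyl‑17‑[(3‑methylbutyl)amino]‑16‑oxo‑2‑(propanoyloxy)heptadeca‑4,9,11‑trienoate | COC(=O)[C@H](C/C(C)=C\CC[C@H](C)/C=C/C=C(\C)CCCC(=O)CNCCC(C)C)OC(=O)CC
F3 | step 9 | methyl (2S,4Z,8S,9E,11E)‑4,8,12‑trimethyl‑17‑{(3‑methylbutyl)[(triphenyl‑λ5‑phosphanylidene)acetyl]amino}‑16‑oxo‑2‑(propanoyloxy)heptadeca‑4,9,11‑trienoate | COC(=O)[C@H](C/C(C)=C\CC[C@H](C)/C=C/C=C(\C)CCCC(=O)CN(CCC(C)C)C(=O)C=P(c1ccccc1)(c1ccccc1)c1ccccc1)OC(=O)CC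
F4 | step 8 | methyl (2S,4Z,8S,9E)‑10‑(1,3,2‑benzodioxaborol‑2‑yl)‑4,8‑dimethyl‑2‑(propanoyloxy)deca‑4,9‑dienoate | COC(=O)[C@H](C/C(C)=C\CC[C@H](C)/C=C/B1Oc2ccccc2O1)OC(=O)CC
F5 | step 8 | methyl (2S,4Z,8S,9E)‑4,8‑dimethyl‑2‑(propanoyloxy)‑10‑(4,4,5,5‑tetramethyl‑1,3,2‑dioxaborolan‑2‑yl)deca‑4,9‑dienoate | COC(=O)[C@H](C/C(C)=C\CC[C@H](C)/C=C/B1OC(C)(C)C(C)(C)O1)OC(=O)CC
F6 | step 8 | diethyl [2‑{[(6E)‑7‑iodo‑6‑methyl‑2‑oxohept‑6‑en‑1‑yl](3‑methylbutyl)amino}‑2‑oxoethyl]phosphonate | CCOP(=O)(CC(=O)N(CCC(C)C)CC(=O)CCC/C(C)=C/I)OCC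
F7 | step 3 | methyl (2S,4Z,8S)‑2‑hydroxy‑4,8‑dimethyldeca‑4,9‑dienoate | COC(=O)[C@H](C/C(C)=C\CC[C@H](C)C=C)O
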